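**Retrosynthetic overview**
1. The strategy rests on ring D, a fully substituted acylphloroglucinol: D1 carries the CH2 link to C8 of flavan ring A, D2 is OH, D3 isobutyryl, D4 OMe, D5 CH3, D6 OH. It is an isobutyryl-primed tetraketide whose single methyl ether (D4) is hard to place by selective O-methylation but can be carried through an open chain as an enol ether.
2. Pilosanol B 18 ⇒ penta-O-benzyl ether 17 by global hydrogenolysis. Rings A, B and C, with C2 (R) and C3 (S), come intact from (+)-catechin.
3. Ring D is the only ring formed, and it is formed last. The D2–D3 bond comes from an intramolecular Claisen condensation of the D3 methylene onto the ester carbon D2 of open-chain 15 (D4 masked as methyl enol ether), followed by aromatization.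
4. 15 ⇒ terminal isobutyrylation at D3 of β-keto ester 12 with Weinreb amide 14. 12 ⇒ D1–D6 bond by C-acylation of the enolate of propanoate 7 with acid chloride 11, made from methyl 2-methylacetoacetate.
5. 7 ⇒ Heck coupling and conjugate reduction on 8-bromo-penta-O-benzylcatechin 4 ⇐ (+)-catechin.

Key step: step 12

Remark on the chemistry: "Fl" below means the (2R,3S)-3,5,7-tris(benzyloxy)-2-[3,4-bis(benzyloxy)phenyl]chroman-8-yl group. Compounds 12 and 15 are assumed to be carried as mixtures of D1 epimers and keto–enol forms, and enol ether 9 is drawn as its E isomer. Neither point matters, because D1 becomes an aromatic carbon and the D4=D5 geometry is lost in the dienolates of steps 11 and 12.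

**Step 1**
Reactants: 1 (+)-catechin
Product: 2 (2R,3S)-5,7-bis(benzyloxy)-2-[3,4-bis(benzyloxy)phenyl]chroman-3-ol
Conditions: BnBr (4.4 equiv), K2CO3, DMF, 0 °C to rt, Ar
Reagents that add atoms: benzyl bromide, BrCc1ccccc1
Why: Williamson etherification in which K2CO3 ionizes only the four phenols and not the secondary C3 alcohol, so the tetra-ether should form with the (2R,3S) centres untouched.

**Step 2**
Reactants: 2 tetra-O-benzylcatechin
Product: 3 (2R,3S)-3,5,7-tris(benzyloxy)-2-[3,4-bis(benzyloxy)phenyl]chroman (penta-O-benzylcatechin)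
Conditions: NaH, BnBr, n-Bu4NI (cat.), DMF, 0 °C to rt
Reagents that add atoms: benzyl bromide, BrCc1ccccc1
Why: Williamson etherification of the sodium alkoxide at C3; with no free phenol left, C2 cannot epimerize through a quinone methide.

**Step 3**
Reactants: 3 penta-O-benzylcatechin
Product: 4 (2R,3S)-8-bromo-3,5,7-tris(benzyloxy)-2-[3,4-bis(benzyloxy)phenyl]chroman (Fl–Br)
Conditions: NBS (1.0 equiv), CH2Cl2, −78 °C to rt
Reagents that add atoms: N-bromosuccinimide, O=C1CCC(=O)N1Br
Why: electrophilic aromatic bromination, which in benzylated flavan-3-ols goes to C8 of the phloroglucinol-type ring A in preference to C6 and to ring B; one equivalent at low temperature should avoid dibromination.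

**Step 4**
Reactants: 4 Fl–Br; 5 methyl acrylate
Product: 6 methyl (E)-3-Fl-acrylate
Conditions: Pd(P(t-Bu)3)2 (5 mol %), Cy2NMe, dioxane, 100 °C
Reagents that add atoms: none
Why: Mizoroki–Heck reaction in which the bulky, electron-rich phosphine on zerovalent palladium allows oxidative addition into the hindered, electron-rich C8–Br bond, and syn insertion with β-hydride elimination gives the E-cinnamate.

**Step 5**
Reactants: 6 methyl (E)-3-Fl-acrylate
Product: 7 methyl 3-Fl-propanoate
Conditions: NiCl2·6H2O (0.3 equiv), NaBH4, MeOH–THF, 0 °C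
Reagents that add atoms: none
Why: conjugate reduction by nickel boride formed from NiCl2 and NaBH4, which saturates the cinnamate C=C but leaves the ester, the benzyl ethers and the flavan C2–O bond alone, where H2 over palladium would not.

**Step 6**
Reactants: 8 methyl 2-methylacetoacetate
Product: 9 methyl (E)-3-methoxy-2-methylbut-2-enoate
Conditions: HC(OMe)3 (neat, 2 equiv), H2SO4 (cat.), rt; then distillation
Reagents that add atoms: trimethyl orthoformate, COC(OC)OC
Why: acid-catalysed ketalization of the ketone by the orthoformate and loss of methanol on distillation (enol ether formation) should give the conjugated β-methoxy enoate, with the E isomer (methoxy trans to the ester) expected as the more stable one.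

**Step 7**
Reactants: 9 methyl (E)-3-methoxy-2-methylbut-2-enoate
Product: 10 (E)-3-methoxy-2-methylbut-2-enoic acid
Conditions: LiOH·H2O, MeOH–H2O, 60 °C; then 1 M HCl to pH 3, 0 °C
Reagents that add atoms: lithium hydroxide, [Li+].[OH-]
Why: saponification of the ester, to which the enol ether is stable in base; brief cold acidification frees the acid without hydrolysing the enol ether.

**Step 8**
Reactants: 10 (E)-3-methoxy-2-methylbut-2-enoic acid
Product: 11 (E)-3-methoxy-2-methylbut-2-enoyl chloride
Conditions: (COCl)2, DMF (cat.), CH2Cl2, 0 °C to rt; evaporate, use crude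
Reagents that add atoms: oxalyl chloride, ClC(=O)C(=O)Cl
Why: acid chloride formation through the Vilsmeier-type chloroiminium species, mild enough for β-alkoxyacryloyl systems and leaving only gaseous by-products.

**Step 9**
Reactants: 7 methyl 3-Fl-propanoate; 11 (E)-3-methoxy-2-methylbut-2-enoyl chloride
Product: 12 methyl (E)-2-(Fl-methyl)-5-methoxy-4-methyl-3-oxohex-4-enoate (both D1 epimers)
Conditions: LiN(SiMe3)2 (2.2 equiv), THF, −78 °C; then 11 (1.2 equiv), −78 °C; aq NH4Cl
Reagents that add atoms: none
Why: crossed Claisen C-acylation of the lithium ester enolate by an acid chloride forms the D1–D6 bond, and the second equivalent of amide base takes up the more acidic β-keto ester as it forms so that the enolate of 7 is not spent as a base.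

**Step 10**
Reactants: 13 isobutyryl chloride
Product: 14 N-methoxy-N-methylisobutyramide
Conditions: MeNH(OMe)·HCl, Et3N (2.2 equiv), CH2Cl2, 0 °C to rt
Reagents that add atoms: N,O-dimethylhydroxylamine hydrochloride, CNOC.Cl
Why: nucleophilic acyl substitution of the acid chloride by the hydroxylamine gives the Weinreb amide.

**Step 11**
Reactants: 12 β-keto ester; 14 N-methoxy-N-methylisobutyramide
Product: 15 methyl (E)-2-(Fl-methyl)-5-methoxy-4,8-dimethyl-3,7-dioxonon-4-enoate (masked tetraketide, both D1 epimers)
Conditions: LiN(i-Pr)2 (2.3 equiv), THF, −78 to −30 °C; then 14 (1.3 equiv), −78 to −20 °C; cold aq NH4Cl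
Reagents that add atoms: none
Why: terminal acylation of a β-polycarbonyl dianion (vinylogous Weiler-type), in which the first equivalent of base forms the β-keto ester enolate and the second removes a proton from the D3 methyl, vinylogous to and cis to the D6 carbonyl; the dianion should react at its terminal carbon because D5 is fully substituted, and the Weinreb amide holds the adduct as a chelate until work-up so that the acidic product neither quenches the dianion nor is acylated twice.

**Step 12**
Reactants: 15 masked tetraketide methyl ester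
Product: 17 penta-O-benzyl pilosanol B, via non-aromatic Claisen adduct 16 (not isolated)
Conditions: Mg(OMe)2 (5 equiv), MeOH–THF, 65 °C, Ar; then cold 1 M HCl
Reagents that add atoms: none
Why: Mg(OMe)2 reversibly removes the D1 and D3 protons, and the D3 carbanion (the isobutyryl ketone enolate, extended through D4=D5 to the D6 carbonyl) adds to the ester carbonyl D2 and expels methoxide to give the 6-acylcyclohex-4-ene-1,3-dione 16, which enolizes at once to the benzene ring with the enol ether oxygen ending as the D4 aryl methyl ether. The closest known reaction type is the biomimetic intramolecular Claisen condensation of 3,5,7-triketo esters to acylphloroglucinols under magnesium methoxide. Ring D closes in the 6-exo-trig mode, and because D4–D5 rotates freely in the dienolate either enol ether geometry should converge on the same ring. No stereocentre is created: the D1 centre of 15 is erased on aromatization, and C2 and C3 of the flavan are not at risk because no free phenol is present to open a quinone methide. The step needs Claisen closure at D2 to win over aldol closure of D1 onto the isobutyryl carbonyl; the substrate secures this because the aldol adduct would carry a quaternary D1 (Fl-methyl and ester) that cannot aromatize and so reverts, the isopropyl group shields that ketone, and magnesium chelation of the two dicarbonyl ends holds D3 near D2. Formation of the acylphloroglucinol magnesium phenoxide should make the closure irreversible.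

**Step 13**
Reactants: 17 penta-O-benzyl pilosanol B
Product: 18 pilosanol B
Conditions: H2 (1 atm), Pd(OH)2/C, THF–MeOH, rt
Reagents that add atoms: none
Why: hydrogenolysis of the five benzyl ethers under neutral conditions, which should leave the diarylmethane bridge, the hydrogen-bonded aryl ketone, the flavan C2–O bond and both stereocentres untouched.

**Compound list**
1 | (+)-catechin, (2R,3S) | O[C@H]1Cc2c(O)cc(O)cc2O[C@@H]1c1ccc(O)c(O)c1 | starting material
2 | (2R,3S)-5,7-bis(benzyloxy)-2-[3,4-bis(benzyloxy)phenyl]chroman-3-ol | c1c(OCc2ccccc2)cc(OCc2ccccc2)c2c1O[C@H](c1ccc(OCc3ccccc3)c(OCc3ccccc3)c1)[C@@H](O)C2 | intermediate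
3 | (2R,3S)-3,5,7-tris(benzyloxy)-2-[3,4-bis(benzyloxy)phenyl]chroman | c1c(OCc2ccccc2)cc(OCc2ccccc2)c2c1O[C@H](c1ccc(OCc3ccccc3)c(OCc3ccccc3)c1)[C@@H](OCc1ccccc1)C2 | intermediate
4 | (2R,3S)-8-bromo-3,5,7-tris(benzyloxy)-2-[3,4-bis(benzyloxy)phenyl]chroman | Brc1c(OCc2ccccc2)cc(OCc2ccccc2)c2c1O[C@H](c1ccc(OCc3ccccc3)c(OCc3ccccc3)c1)[C@@H](OCc1ccccc1)C2 | intermediate
5 | methyl acrylate | C=CC(=O)OC | starting material
6 | methyl (E)-3-[(2R,3S)-3,5,7-tris(benzyloxy)-2-(3,4-bis(benzyloxy)phenyl)chroman-8-yl]acrylate | COC(=O)/C=C/c1c(OCc2ccccc2)cc(OCc2ccccc2)c2c1O[C@H](c1ccc(OCc3ccccc3)c(OCc3ccccc3)c1)[C@@H](OCc1ccccc1)C2 | intermediate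
7 | methyl 3-[(2R,3S)-3,5,7-tris(benzyloxy)-2-(3,4-bis(benzyloxy)phenyl)chroman-8-yl]propanoate | COC(=O)CCc1c(OCc2ccccc2)cc(OCc2ccccc2)c2c1O[C@H](c1ccc(OCc3ccccc3)c(OCc3ccccc3)c1)[C@@H](OCc1ccccc1)C2 | intermediate
8 | methyl 2-methylacetoacetate | CC(=O)C(C)C(=O)OC | starting material
9 | methyl (E)-3-methoxy-2-methylbut-2-enoate | C/C(OC)=C(C)\C(=O)OC | intermediate
10 | (E)-3-methoxy-2-methylbut-2-enoic acid | C/C(OC)=C(C)\C(=O)O | intermediate
11 | (E)-3-methoxy-2-methylbut-2-enoyl chloride | C/C(OC)=C(C)\C(=O)Cl | intermediate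
12 | methyl (E)-5-methoxy-4-methyl-3-oxo-2-{[(2R,3S)-3,5,7-tris(benzyloxy)-2-(3,4-bis(benzyloxy)phenyl)chroman-8-yl]methyl}hex-4-enoate (epimers at C2 of the chain) | C/C(OC)=C(C)\C(=O)C(Cc1c(OCc2ccccc2)cc(OCc2ccccc2)c2c1O[C@H](c1ccc(OCc3ccccc3)c(OCc3ccccc3)c1)[C@@H](OCc1ccccc1)C2)C(=O)OC | intermediate
13 | isobutyryl chloride | CC(C)C(Cl)=O | starting material
14 | N-methoxy-N-methylisobutyramide | CC(C)C(=O)N(C)OC | intermediate
15 | methyl (E)-5-methoxy-4,8-dimethyl-3,7-dioxo-2-{[(2R,3S)-3,5,7-tris(benzyloxy)-2-(3,4-bis(benzyloxy)phenyl)chroman-8-yl]methyl}non-4-enoate (epimers at C2 of the chain) | CC(C)C(=O)C/C(OC)=C(C)\C(=O)C(Cc1c(OCc2ccccc2)cc(OCc2ccccc2)c2c1O[C@H](c1ccc(OCc3ccccc3)c(OCc3ccccc3)c1)[C@@H](OCc1ccccc1)C2)C(=O)OC | intermediate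
16 | 6-(2-methylpropanoyl)-5-methoxy-4-methyl-2-{[(2R,3S)-3,5,7-tris(benzyloxy)-2-(3,4-bis(benzyloxy)phenyl)chroman-8-yl]methyl}cyclohex-4-ene-1,3-dione (not isolated) | COC1=C(C)C(=O)C(Cc2c(OCc3ccccc3)cc(OCc3ccccc3)c3c2O[C@H](c2ccc(OCc4ccccc4)c(OCc4ccccc4)c2)[C@@H](OCc2ccccc2)C3)C(=O)C1C(=O)C(C)C | intermediate
17 | penta-O-benzyl pilosanol B: 1-(2,4-dihydroxy-6-methoxy-5-methyl-3-{[(2R,3S)-3,5,7-tris(benzyloxy)-2-(3,4-bis(benzyloxy)phenyl)chroman-8-yl]methyl}phenyl)-2-methylpropan-1-one | COc1c(C)c(O)c(Cc2c(OCc3ccccc3)cc(OCc3ccccc3)c3c2O[C@H](c2ccc(OCc4ccccc4)c(OCc4ccccc4)c2)[C@@H](OCc2ccccc2)C3)c(O)c1C(=O)C(C)C | intermediate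
18 | pilosanol B, (2R,3S) | COc1c(C)c(O)c(Cc2c(O)cc(O)c3c2O[C@H](c2ccc(O)c(O)c2)[C@@H](O)C3)c(O)c1C(=O)C(C)C | target

**Step count and risks**
Total step count: 13. Longest linear sequence: 9 steps from (+)-catechin (steps 1, 2, 3, 4, 5, 9, 11, 12, 13).

Steps most likely to fail:

Step 12. With D1 held as its magnesium β-keto ester enolate and flanked by the bulky flavanylmethyl group, addition of D3 to the ester carbonyl may be slower than methoxide-induced retro-Claisen cleavage of the D1–D6 or the isobutyryl–D3 bond, so the chain would fragment instead of closing. The fallback closes ring D before it is joined to the flavan; it sets out from 11, 14 and 4 and returns at 17. The lithium enolate of methyl acetate (LiN(SiMe3)2, THF, −78 °C) would be acylated with 11 to methyl (E)-5-methoxy-4-methyl-3-oxohex-4-enoate F1. Its dianion (LiN(i-Pr)2, 2.2 equiv) would be acylated with 14 to methyl (E)-5-methoxy-4,8-dimethyl-3,7-dioxonon-4-enoate F2. Mg(OMe)2 in MeOH should close this chain, which is unsubstituted at D1 and so matches the triketo ester precedent directly, to 1-(4,6-dihydroxy-2-methoxy-3-methylphenyl)-2-methylpropan-1-one F3. In parallel, bromide 4 would undergo bromine–lithium exchange (n-BuLi, THF, −78 °C) and trapping with formaldehyde from cracked paraformaldehyde to give [(2R,3S)-3,5,7-tris(benzyloxy)-2-(3,4-bis(benzyloxy)phenyl)chroman-8-yl]methanol F4. Acid-catalysed Friedel–Crafts benzylation (Sc(OTf)3 cat., CH2Cl2, 0 °C, excess F3) at D1, the only free position of F3 and flanked by two hydroxyls, with the oxygen-stabilized benzylic cation from F4 should give 17.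

Step 11. Proton transfer from the α-branched amide to the dianion, or slow addition of the delocalized terminal carbanion to an amide carbonyl, may return 12 unchanged. The fallback attaches the same carbons at the aldehyde oxidation level; it sets out from 12 and returns at 15. The dianion of 12 (LiN(i-Pr)2, THF, −78 °C) would be trapped with isobutyraldehyde in a vinylogous aldol addition to give methyl (E)-7-hydroxy-5-methoxy-4,8-dimethyl-3-oxo-2-{[(2R,3S)-3,5,7-tris(benzyloxy)-2-(3,4-bis(benzyloxy)phenyl)chroman-8-yl]methyl}non-4-enoate F5. Oxidation of the secondary alcohol with Dess–Martin periodinane (NaHCO3, CH2Cl2) should then give 15.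

Step 4. Slow oxidative addition and slow alkene insertion at the doubly ortho-oxygenated aryl–palladium species may end in protodebromination instead of coupling. The fallback avoids palladium; it sets out from 4 and returns at 6. Bromine–lithium exchange (n-BuLi, THF, −78 °C) and formylation with DMF would give (2R,3S)-3,5,7-tris(benzyloxy)-2-[3,4-bis(benzyloxy)phenyl]chroman-8-carbaldehyde F6. Horner–Wadsworth–Emmons olefination with trimethyl phosphonoacetate (NaH, THF, 0 °C) should then give the E-cinnamate 6.

**Further compounds**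
F1 | step 12 | methyl (E)-5-methoxy-4-methyl-3-oxohex-4-enoate | C/C(OC)=C(C)\C(=O)CC(=O)OC
F2 | step 12 | methyl (E)-5-methoxy-4,8-dimethyl-3,7-dioxonon-4-enoate | CC(C)C(=O)C/C(OC)=C(C)\C(=O)CC(=O)OC
F3 | step 12 | 1-(4,6-dihydroxy-2-methoxy-3-methylphenyl)-2-methylpropan-1-one | COc1c(C)c(O)cc(O)c1C(=O)C(C)C
F4 | step 12 | [(2R,3S)-3,5,7-tris(benzyloxy)-2-(3,4-bis(benzyloxy)phenyl)chroman-8-yl]methanol | OCc1c(OCc2ccccc2)cc(OCc2ccccc2)c2c1O[C@H](c1ccc(OCc3ccccc3)c(OCc3ccccc3)c1)[C@@H](OCc1ccccc1)C2
F5 | step 11 | methyl (E)-7-hydroxy-5-methoxy-4,8-dimethyl-3-oxo-2-{[(2R,3S)-3,5,7-tris(benzyloxy)-2-(3,4-bis(benzyloxy)phenyl)chroman-8-yl]methyl}non-4-enoate | CC(C)C(O)C/C(OC)=C(C)\C(=O)C(Cc1c(OCc2ccccc2)cc(OCc2ccccc2)c2c1O[C@H](c1ccc(OCc3ccccc3)c(OCc3ccccc3)c1)[C@@H](OCc1ccccc1)C2)C(=O)OC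
F6 | step 4 | (2R,3S)-3,5,7-tris(benzyloxy)-2-[3,4-bis(benzyloxy)phenyl]chroman-8-carbaldehyde | O=Cc1c(OCc2ccccc2)cc(OCc2ccccc2)c2c1O[C@H](c1ccc(OCc3ccccc3)c(OCc3ccccc3)c1)[C@@H](OCc1ccccc1)C2
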